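Partner, fed into a stirred racemate over a single-handed catalyst, is the first setting to turn.

- Tuesday's: left-handed substrate 0.50 M; right-handed substrate 0.50 M; partner 0.80 M (fed, over 5.0 s); precatalyst 90 mM; run made earlier
- flask: left-handed substrate 0.50 M; partner 0.400 M (fed, over 5.0 s); precatalyst 90 mM; right-handed substrate 0.50 M; time 20 min

Tuesday's run (percent of the left-handed substrate and right-handed substrate together charged)

| time / s | left-handed substrate / % | left-handed product / % | right-handed substrate / % |
|---|---|---|---|
| 10.0 | 46.5 | 3.3 | 48.2 |
| 15.0 | 41.6 | 8.2 | 46.3 |
| 20.0 | 36.3 | 13.7 | 44.7 |
| 30.0 | 23.5 | 26.0 | 40.8 |
| 50.0 | 8.7 | 41.2 | 34.8 |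
| 80.0 | 1.7 | 48.3 | 31.0 |
| 120 | 0.3 | 49.4 | 29.0 |

(standard deviation of a reading: 0.3 percentage points)

- free catalyst is single-handed; left-handed substrate and right-handed substrate are mirror images of each other, charged as a racemate, each of them at the stated concentration
- the analysis behind the earlier runs scatters by 0.3 percentage points, standard deviation
- the reaction counts as stopped when no species that holds the left-handed substrate and right-handed substrate together changes by six tenths of a point or more over the second half of the time

* at 20 min, what has stopped the reaction, if anything has (no working catalyst is left / all of the left-handed substrate has reacted / it is still moving / forward and back rates have come level / the partner has run out first)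
* part of the left-handed substrate and right-handed substrate together gone at 20 min
* the left-handed product standing at 20 min, as a percentage of the left-handed substrate and right-handed substrate together charged
* the right-handed substrate standing at 20 min, as a percentage of the left-handed substrate and right-handed substrate together charged

**Partner.** In Tuesday's run, left-handed substrate plus product still total 49.7% at 120 s, so that path is clean. Assume each substrate lost, of either hand, takes one partner. Define the ceiling F as partner charged over both substrates charged:

F = 40.0%

**Time.** Tuesday's left-handed substrate falls with a time constant of 21.0 s, and 56.5% of both substrates had gone by 50.0 s, more than this flask's F. With 20 min far longer, expect partner, the limiting reagent, to stop this flask at F.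

**Feed.** This flask's feed of 5.0 s is shorter than Tuesday's time constant, so count it as one dose.

**Precatalyst.** Keep 90 mM, as on Tuesday. By hand, expect it to move the pace; F does not contain it.

**Split.** Take the selectivity factor s, the ratio of the log falls of the two substrates. Tuesday's s, multiplied by the partner left as a fraction of both substrates charged, gives g. It reads 2.23 from 10.0 s to 20.0 s, and 2.12 from 30.0 s to 50.0 s. In this flask, partner left averages F/2, so the first reading of g gives s = 11.2. Iterate on h, each substrate's share:

h = 50.0%

first round, F taken from left-handed substrate: right-handed substrate 43.3%

second round, that loss put back: right-handed substrate 45.3%, left-handed product 35.3%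

The forecast gives the partner has run out first, 40%, 36.3% and 46.3%: “partner should run out, fixing conversion at 40%”. My product and right-handed substrate are lower.

The flask gives the partner has run out first, 39.6%, 33.2% and 45.6%.

    free catalyst + right-handed substrate ⇌ catalyst intermediate B (K = 0.870 L mol⁻¹, k = 37.0 L mol⁻¹ s⁻¹)
    2 free catalyst ⇌ resting dimer, settled at all times (K = 6.00 L mol⁻¹)
    partner + catalyst intermediate A → free catalyst + left-handed product (k = 4.30 L mol⁻¹ s⁻¹)
    free catalyst + left-handed substrate ⇌ catalyst intermediate A (K = 33.0 L mol⁻¹, k = 2.80 L mol⁻¹ s⁻¹)
    partner + catalyst intermediate B → free catalyst + right-handed product (k = 1.40 L mol⁻¹ s⁻¹)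
    partner + precatalyst → free catalyst + spent reagent (k = 0.0250 L mol⁻¹ s⁻¹)

Moved alone up or down by the same factor, the settings shift this flask's left-handed product at most as partner (8.3 points), then precatalyst (0.35 points); the gradual feed and the longer run leave its right-handed substrate unmoved. Now charge a neighbour flask with 0.16 M of partner:

F = 16.0%, s = 27.9

first round: right-handed substrate 49.3%; second round: right-handed substrate 49.3%, left-handed product 15.3%

The neighbour flask stands at 15.9% gone, 49.3% right-handed substrate and 13.9% left-handed product.

Readings and results are calculated with made-up constants; noise was put on by code.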